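**Retrosynthetic overview**

1. Target 14 ⇐ 13 by global desilylation. 13 ⇐ 11 by breaking C2–C3: the pyranone ring (O1, C2, C3, C4, C4a, C8a) comes from ring contraction of the seven-membered ring of a 2H-1,3-benzodioxepine (O1, C2, O3, C3, C4, C4a, C8a). C2 migrates from O3 to C3, O3 leaves the ring and becomes the 3-hydroxyl oxygen, and the same step sets C2 and C3.
2. Enabling feature: C2 is an aldehyde-level carbon (bonded to O1 and the 4-hydroxyphenyl ring) next to C3, which bears oxygen and is α to the C4 ketone. C2 can therefore be stored as the mixed O1/O3 acetal of 4-hydroxybenzaldehyde, and the C4 ketone, as its C3=C4 enol silane inside the seven-membered ring, is the built-in nucleophile.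
3. 11 ⇐ 9 (enol silylation) ⇐ 7 + 8 (acetalisation forms O1–C2 and O3–C2); 7 ⇐ 4 by α-oxygenation of the acetyl group (introduces O3).
4. 4 ⇐ 1 + 2: C-geranylation of phloroacetophenone, then silylation of the two unhindered phenols so that only the O1 phenol stays free.
5. Ring order: both benzene rings are bought; seven-membered acetal ring (step 5); six-membered pyranone ring by contraction (step 7).

Key step: step 7

Remark: the sense of induction of the chiral acid in step 7 cannot be predicted from first principles; it is assumed that the antipode giving (2R) is identified in a test run and used.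

("Geranyl" = (2E)-3,7-dimethylocta-2,6-dien-1-yl; TIPS = triisopropylsilyl, TBS = tert-butyldimethylsilyl, TES = triethylsilyl, TMS = trimethylsilyl.)

**Route**

Step 1
Reactants: 1 2,4,6-trihydroxyacetophenone; 2 (E)-geranyl bromide
Product: 3 1-(3-geranyl-2,4,6-trihydroxyphenyl)ethanone
Conditions: 2 (0.9 equiv), K2CO3 (anhydrous), acetone, reflux
Reagents that add atoms: none
Why: C-alkylation of the ambident phloroglucinol-type phenoxide at a ring carbon (SN2 at the primary allylic bromide, E geometry untouched); the two free ring positions of 1 are equivalent, so only one mono-C-geranyl isomer can form, and sub-stoichiometric 2 limits bis- and O-alkylation.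

Step 2
Reactants: 3 1-(3-geranyl-2,4,6-trihydroxyphenyl)ethanone
Product: 4 1-[3-geranyl-2-hydroxy-4,6-bis(triisopropylsilyloxy)phenyl]ethanone
Conditions: TIPSCl (2.1 equiv), imidazole, DMF, 0 °C → rt
Reagents that add atoms: triisopropylsilyl chloride, CC(C)[Si](Cl)(C(C)C)C(C)C
Why: Silyl ether formation ordered by accessibility: the non-chelated 4-OH and the less hindered 6-OH react with the bulky silyl chloride, whereas the 2-OH, flanked by the geranyl CH2 and held in the hydrogen bond to the acetyl group, should stay free.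

Step 3
Reactants: 4 1-[3-geranyl-2-hydroxy-4,6-bis(triisopropylsilyloxy)phenyl]ethanone
Product: 5 trimethyl{1-[3-geranyl-4,6-bis(triisopropylsilyloxy)-2-(trimethylsilyloxy)phenyl]ethenyloxy}silane
Conditions: TMSOTf (2.3 equiv), Et3N (4 equiv), CH2Cl2, 0 °C; concentration, pentane, filtration (no aqueous work-up)
Reagents that add atoms: trimethylsilyl trifluoromethanesulfonate, C[Si](C)(C)OS(=O)(=O)C(F)(F)F
Why: Soft enolisation with O-silylation turns the methyl ketone into its only possible enol silane and caps the chelated phenol in the same operation; the geranyl alkenes and aryl TIPS ethers are inert to the buffered silyl triflate.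

Step 4
Reactants: 5 trimethyl{1-[3-geranyl-4,6-bis(triisopropylsilyloxy)-2-(trimethylsilyloxy)phenyl]ethenyloxy}silane
Product: 7 1-[3-geranyl-4,6-bis(triisopropylsilyloxy)-2-(trimethylsilyloxy)phenyl]-2-(trimethylsilyloxy)ethanone, via silyloxy epoxide 6 (not isolated)
Conditions: DMDO (1.0 equiv, dried acetone solution), CH2Cl2, −78 °C → rt; evaporation, used crude
Reagents that add atoms: dimethyldioxirane, CC1(C)OO1
Why: Rubottom oxidation: the electron-rich 1,1-disubstituted enol silane should be epoxidised by neutral DMDO at −78 °C far faster than the two isolated trisubstituted alkenes, and epoxide 6 opens with 1,4-silyl shift to the α-silyloxy ketone, which is already the bis-TMS ether needed in step 5.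

Step 5
Reactants: 7 1-[3-geranyl-4,6-bis(triisopropylsilyloxy)-2-(trimethylsilyloxy)phenyl]-2-(trimethylsilyloxy)ethanone; 8 4-(tert-butyldimethylsilyloxy)benzaldehyde
Product: 9 rac-2-[4-(tert-butyldimethylsilyloxy)phenyl]-9-geranyl-6,8-bis(triisopropylsilyloxy)-2H-1,3-benzodioxepin-5(4H)-one
Conditions: 8 (1.1 equiv), TMSOTf (10 mol%), CH2Cl2, −78 °C; pyridine quench; Et3N-deactivated silica
Reagents that add atoms: none
Why: Noyori acetalisation (aldehyde plus two silyl ethers under catalytic TMSOTf, driven by formation of the disiloxane): the primary OTMS oxygen adds first and the resulting oxocarbenium ion is captured by the neighbouring aryl OTMS oxygen to close the seven-membered mixed acetal under aprotic, cold conditions that spare the geranyl chain and the aryl silyl ethers; the acetal carbon forms racemic, which is of no consequence because step 7 erases it.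

Step 6
Reactants: 9 rac-2-[4-(tert-butyldimethylsilyloxy)phenyl]-9-geranyl-6,8-bis(triisopropylsilyloxy)-2H-1,3-benzodioxepin-5(4H)-one
Product: 11 rac-2-[4-(tert-butyldimethylsilyloxy)phenyl]-9-geranyl-5-(triethylsilyloxy)-6,8-bis(triisopropylsilyloxy)-2H-1,3-benzodioxepine, via potassium enolate 10 (not isolated)
Conditions: KHMDS (1.15 equiv), THF, −78 °C; then TESCl (1.3 equiv), −78 → −40 °C; pentane, filtration through basic alumina
Reagents that add atoms: chlorotriethylsilane, CC[Si](Cl)(CC)CC
Why: Kinetic deprotonation at the only enolisable position (the O3–CH2 group α to the ketone) and O-silylation of the potassium enolate give the endocyclic, necessarily cis, enol silane, i.e. a cyclic vinyl acetal; the enolate has no β-leaving group and base leaves the acetal intact.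

Step 7
Reactants: 11 rac-2-[4-(tert-butyldimethylsilyloxy)phenyl]-9-geranyl-5-(triethylsilyloxy)-6,8-bis(triisopropylsilyloxy)-2H-1,3-benzodioxepine
Product: 13 (2R,3R)-2-[4-(tert-butyldimethylsilyloxy)phenyl]-8-geranyl-3-(triethylsilyloxy)-5,7-bis(triisopropylsilyloxy)chroman-4-one, via ring-opened aryloxocarbenium ion 12 (not isolated)
Conditions: confined chiral imidodiphosphorimidate (IDPi) Brønsted acid (3 mol%, antipode giving 2R; silylated in situ by a trace of 11), toluene, −78 → −40 °C; Et3N quench
Reagents that add atoms: none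
Why: Proposed new method: the silylated chiral acid (Et3Si+ paired with the confined IDPi anion) silylates the vinyl-ether oxygen O3 of the cyclic vinyl acetal 11, the C2–O3 bond ionises to the planar aryloxocarbenium ion 12 (stabilised by O1 and the 4-silyloxyphenyl group; the racemic acetal centre is erased, so the step is enantioconvergent), C3 of the tethered enediol bis(silyl ether) bonds to C2, and the C4 silyloxocarbenium hands Et3Si+ back to the anion, so that overall C2 moves from O3 to C3, the silyl group from O4 to O3, and O3 leaves the ring (7 → 6). The closest known reaction type is the acid-promoted Petasis–Ferrier-type O→C rearrangement of cyclic vinyl acetals, including the ring contraction of seven-membered 4,5-dihydro-1,3-dioxepines (also under chiral phosphoric acid catalysis), together with counter-anion-directed Mukaiyama additions of enol silanes to acetal-derived oxocarbenium ions under silylium/IDPi catalysis; new here is an endocyclic α-oxygenated enol silane that delivers the acetal carbon to the carbon next to the departing oxygen. The pyranone ring closes in a 6-(enolendo)-endo-trig mode, geometrically a disrotatory oxa-6π closure of the O1=C2 / C8a=C4a / C4=C3 array. C2 (R) is set by the chiral counter-anion, which selects the face of the oxocarbenium ion (the helical sense of the closure); C3 (R) is set relative to C2 by geometry, because the (E)-oxocarbenium ion carries its aryl group outward while the enol inherited from the ring carries O3 inward (cis to C4a) and H outward, which on disrotatory closure places aryl and OSiEt3 trans, and any cis isomer would drain to the diequatorial trans isomer by enolisation at C3 without touching C2. The step needs C3- rather than C4-attack (secured by the aryl-conjugated silyloxocarbenium formed and by the six- versus five-membered ring), C–C closure rather than Prins capture by the geranyl alkene or Friedel–Crafts attack (the enol silane is orders of magnitude more nucleophilic and lies next to C2 at the moment of ionisation, and the only free arene position is flanked by two OTIPS groups), and exchange of the two faces of 12 by rotation about C8a–O1 faster than collapse (favoured by the long-lived aryl-stabilised cation and the bulky inward silyloxy group).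

Step 8
Reactants: 13 (2R,3R)-2-[4-(tert-butyldimethylsilyloxy)phenyl]-8-geranyl-3-(triethylsilyloxy)-5,7-bis(triisopropylsilyloxy)chroman-4-one
Product: 14 (2R,3R)-8-geranyl-3,5,7-trihydroxy-2-(4-hydroxyphenyl)chroman-4-one (CNP0187235.1)
Conditions: TBAF (6 equiv), AcOH (6 equiv), THF, 0 °C → rt
Reagents that add atoms: none
Why: Fluoride cleavage of the three aryl silyl ethers and the secondary TES ether under acetic acid buffering, which keeps the phenols protonated so that neither quinone-methide ring opening (C2 epimerisation) nor C3 enolisation should occur, and which is harmless to the geranyl chain.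

**Compound list**

1 | 1-(2,4,6-trihydroxyphenyl)ethanone (2,4,6-trihydroxyacetophenone) | CC(=O)c1c(O)cc(O)cc1O | starting material
2 | (E)-geranyl bromide, (2E)-1-bromo-3,7-dimethylocta-2,6-diene | CC(C)=CCC/C(C)=C/CBr | starting material
3 | 1-(3-geranyl-2,4,6-trihydroxyphenyl)ethanone | CC(C)=CCC/C(C)=C/Cc1c(O)cc(O)c(C(C)=O)c1O | intermediate
4 | 1-[3-geranyl-2-hydroxy-4,6-bis(triisopropylsilyloxy)phenyl]ethanone | CC(C)=CCC/C(C)=C/Cc1c(O[Si](C(C)C)(C(C)C)C(C)C)cc(O[Si](C(C)C)(C(C)C)C(C)C)c(C(C)=O)c1O | intermediate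
5 | trimethyl{1-[3-geranyl-4,6-bis(triisopropylsilyloxy)-2-(trimethylsilyloxy)phenyl]ethenyloxy}silane | CC(C)=CCC/C(C)=C/Cc1c(O[Si](C(C)C)(C(C)C)C(C)C)cc(O[Si](C(C)C)(C(C)C)C(C)C)c(C(=C)O[Si](C)(C)C)c1O[Si](C)(C)C | intermediate
6 | rac-2-[3-geranyl-4,6-bis(triisopropylsilyloxy)-2-(trimethylsilyloxy)phenyl]-2-(trimethylsilyloxy)oxirane | CC(C)=CCC/C(C)=C/Cc1c(O[Si](C(C)C)(C(C)C)C(C)C)cc(O[Si](C(C)C)(C(C)C)C(C)C)c(C2(O[Si](C)(C)C)CO2)c1O[Si](C)(C)C | intermediate (not isolated)
7 | 1-[3-geranyl-4,6-bis(triisopropylsilyloxy)-2-(trimethylsilyloxy)phenyl]-2-(trimethylsilyloxy)ethanone | CC(C)=CCC/C(C)=C/Cc1c(O[Si](C(C)C)(C(C)C)C(C)C)cc(O[Si](C(C)C)(C(C)C)C(C)C)c(C(=O)CO[Si](C)(C)C)c1O[Si](C)(C)C | intermediate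
8 | 4-(tert-butyldimethylsilyloxy)benzaldehyde | CC(C)(C)[Si](C)(C)Oc1ccc(C=O)cc1 | starting material
9 | rac-2-[4-(tert-butyldimethylsilyloxy)phenyl]-9-geranyl-6,8-bis(triisopropylsilyloxy)-2H-1,3-benzodioxepin-5(4H)-one | CC(C)=CCC/C(C)=C/Cc1c(O[Si](C(C)C)(C(C)C)C(C)C)cc(O[Si](C(C)C)(C(C)C)C(C)C)c2c1OC(c1ccc(O[Si](C)(C)C(C)(C)C)cc1)OCC2=O | intermediate
10 | potassium enolate of 9 (potassium 2-aryl-9-geranyl-6,8-bis(triisopropylsilyloxy)-2H-1,3-benzodioxepin-5-olate) | CC(C)=CCC/C(C)=C/Cc1c(O[Si](C(C)C)(C(C)C)C(C)C)cc(O[Si](C(C)C)(C(C)C)C(C)C)c2c1OC(c1ccc(O[Si](C)(C)C(C)(C)C)cc1)OC=C2[O-].[K+] | intermediate (not isolated)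
11 | rac-2-[4-(tert-butyldimethylsilyloxy)phenyl]-9-geranyl-5-(triethylsilyloxy)-6,8-bis(triisopropylsilyloxy)-2H-1,3-benzodioxepine | CC(C)=CCC/C(C)=C/Cc1c(O[Si](C(C)C)(C(C)C)C(C)C)cc(O[Si](C(C)C)(C(C)C)C(C)C)c2c1OC(c1ccc(O[Si](C)(C)C(C)(C)C)cc1)OC=C2O[Si](CC)(CC)CC | intermediate
12 | ring-opened (E)-aryloxocarbenium ion: {2-[(E)-1,2-bis(triethylsilyloxy)ethenyl]-6-geranyl-3,5-bis(triisopropylsilyloxy)phenyl}[4-(tert-butyldimethylsilyloxy)benzylidene]oxonium, paired with the chiral IDPi anion | CC(C)=CCC/C(C)=C/Cc1c(O[Si](C(C)C)(C(C)C)C(C)C)cc(O[Si](C(C)C)(C(C)C)C(C)C)c(/C(O[Si](CC)(CC)CC)=C\O[Si](CC)(CC)CC)c1/[O+]=C/c1ccc(O[Si](C)(C)C(C)(C)C)cc1 | intermediate (not isolated)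
13 | (2R,3R)-2-[4-(tert-butyldimethylsilyloxy)phenyl]-8-geranyl-3-(triethylsilyloxy)-5,7-bis(triisopropylsilyloxy)chroman-4-one | CC(C)=CCC/C(C)=C/Cc1c(O[Si](C(C)C)(C(C)C)C(C)C)cc(O[Si](C(C)C)(C(C)C)C(C)C)c2c1O[C@H](c1ccc(O[Si](C)(C)C(C)(C)C)cc1)[C@@H](O[Si](CC)(CC)CC)C2=O | intermediate
14 | (2R,3R)-8-geranyl-3,5,7-trihydroxy-2-(4-hydroxyphenyl)chroman-4-one (CNP0187235.1) | CC(C)=CCC/C(C)=C/Cc1c(O)cc(O)c2c1O[C@H](c1ccc(O)cc1)[C@@H](O)C2=O | target

**Step count and risks**

Total steps: 8. Longest linear sequence: 8 steps (1 → 14).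

Steps most likely to fail:

1. Step 7 (Proposed new method). The ion pair may collapse before its two faces have exchanged, so that the configuration of the racemic acetal is copied into the product, or the chiral anion may discriminate the faces poorly; turnover may also stall by silylium binding to the product ketone. Fallback with known chemistry, setting out from 4 and returning at 14:
   - The free phenol of 4 is capped (MOMCl, NaH, DMF, 0 °C) to give 1-[3-geranyl-2-(methoxymethoxy)-4,6-bis(triisopropylsilyloxy)phenyl]ethanone F1.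
   - Its lithium enolate (LiHMDS, THF, −78 °C) adds to 8 to give the aldol adduct 1-aryl-3-hydroxy-3-[4-(tert-butyldimethylsilyloxy)phenyl]propan-1-one F2.
   - F2 is dehydrated (MsCl, Et3N, CH2Cl2, 0 °C → rt) through the 3-(methanesulfonyloxy) ketone F3, which eliminates in the flask, to the (E)-chalcone F4.
   - Juliá–Colonna epoxidation under non-aqueous conditions (urea–H2O2, DBU, poly-L-leucine, THF), which leaves the electron-rich geranyl alkenes alone, should give the (αR,βS)-epoxy ketone F5.
   - Dilute methanolic HCl (0 °C → rt) removes the chelation-activated MOM group, and the freed phenol opens the epoxide at the benzylic carbon with inversion (6-endo) to the (2R,3R)-3-hydroxychromanone tris(silyl ether) F6.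
   - F6 is desilylated under the conditions of step 8 to 14. Here C3 comes from the catalyst-controlled epoxidation and C2 from the stereospecific epoxide opening.

2. Step 5. Closure of the seven-membered mixed aryl/alkyl acetal may lose to intermolecular acetal formation, or the labile acetal may hydrolyse on isolation. Fallback, setting out from 7 and 8 and returning at 9: the kinetic silyl-transfer acetalisation is replaced by equilibrium-controlled acetal exchange on the free diol.
   - The two TMS ethers of 7 are methanolysed (MeOH, cat. citric acid, 0 °C) to 1-[3-geranyl-2-hydroxy-4,6-bis(triisopropylsilyloxy)phenyl]-2-hydroxyethanone F7.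
   - 8 is converted (HC(OMe)3, cat. PPTS, MeOH) into 4-(tert-butyldimethylsilyloxy)benzaldehyde dimethyl acetal F8.
   - F7 and F8 (cat. PPTS, benzene, 5 Å sieves, 45 °C, high dilution, removal of methanol) should give 9.

3. Step 2. Silylation of the hindered 2-OH may compete with that of the 6-OH (poor regioselectivity between the two ortho hydroxyls). Fallback, setting out from 1 and returning at 4, with geranylation postponed:
   - 1 is bis-silylated first (TIPSCl, imidazole, DMF); the two ortho hydroxyls are equivalent and the second stays chelated, so only 1-[2-hydroxy-4,6-bis(triisopropylsilyloxy)phenyl]ethanone F9 can form.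
   - Iodination (NIS, CH2Cl2, 0 °C) ortho to the free phenol (the other free position lies between two OTIPS groups) gives 1-[2-hydroxy-3-iodo-4,6-bis(triisopropylsilyloxy)phenyl]ethanone F10.
   - Stille coupling with (E)-geranyltributylstannane (Pd2(dba)3, AsPh3, CuI, DMF, 50 °C) places the geranyl group on the carbon next to the free hydroxyl and gives 4 with unambiguous regiochemistry.

**Further compounds**

F1 | step 7 | 1-[3-geranyl-2-(methoxymethoxy)-4,6-bis(triisopropylsilyloxy)phenyl]ethanone | CC(C)=CCC/C(C)=C/Cc1c(O[Si](C(C)C)(C(C)C)C(C)C)cc(O[Si](C(C)C)(C(C)C)C(C)C)c(C(C)=O)c1OCOC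
F2 | step 7 | rac-1-[3-geranyl-2-(methoxymethoxy)-4,6-bis(triisopropylsilyloxy)phenyl]-3-hydroxy-3-[4-(tert-butyldimethylsilyloxy)phenyl]propan-1-one | CC(C)=CCC/C(C)=C/Cc1c(O[Si](C(C)C)(C(C)C)C(C)C)cc(O[Si](C(C)C)(C(C)C)C(C)C)c(C(=O)CC(O)c2ccc(O[Si](C)(C)C(C)(C)C)cc2)c1OCOC
F3 | step 7 | rac-3-[3-geranyl-2-(methoxymethoxy)-4,6-bis(triisopropylsilyloxy)phenyl]-3-oxo-1-[4-(tert-butyldimethylsilyloxy)phenyl]propyl methanesulfonate | CC(C)=CCC/C(C)=C/Cc1c(O[Si](C(C)C)(C(C)C)C(C)C)cc(O[Si](C(C)C)(C(C)C)C(C)C)c(C(=O)CC(OS(C)(=O)=O)c2ccc(O[Si](C)(C)C(C)(C)C)cc2)c1OCOC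
F4 | step 7 | (E)-1-[3-geranyl-2-(methoxymethoxy)-4,6-bis(triisopropylsilyloxy)phenyl]-3-[4-(tert-butyldimethylsilyloxy)phenyl]prop-2-en-1-one | CC(C)=CCC/C(C)=C/Cc1c(O[Si](C(C)C)(C(C)C)C(C)C)cc(O[Si](C(C)C)(C(C)C)C(C)C)c(C(=O)/C=C/c2ccc(O[Si](C)(C)C(C)(C)C)cc2)c1OCOC
F5 | step 7 | [3-geranyl-2-(methoxymethoxy)-4,6-bis(triisopropylsilyloxy)phenyl]{(2R,3S)-3-[4-(tert-butyldimethylsilyloxy)phenyl]oxiran-2-yl}methanone | CC(C)=CCC/C(C)=C/Cc1c(O[Si](C(C)C)(C(C)C)C(C)C)cc(O[Si](C(C)C)(C(C)C)C(C)C)c(C(=O)[C@@H]2O[C@H]2c2ccc(O[Si](C)(C)C(C)(C)C)cc2)c1OCOC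
F6 | step 7 | (2R,3R)-2-[4-(tert-butyldimethylsilyloxy)phenyl]-8-geranyl-3-hydroxy-5,7-bis(triisopropylsilyloxy)chroman-4-one | CC(C)=CCC/C(C)=C/Cc1c(O[Si](C(C)C)(C(C)C)C(C)C)cc(O[Si](C(C)C)(C(C)C)C(C)C)c2c1O[C@H](c1ccc(O[Si](C)(C)C(C)(C)C)cc1)[C@@H](O)C2=O
F7 | step 5 | 1-[3-geranyl-2-hydroxy-4,6-bis(triisopropylsilyloxy)phenyl]-2-hydroxyethanone | CC(C)=CCC/C(C)=C/Cc1c(O[Si](C(C)C)(C(C)C)C(C)C)cc(O[Si](C(C)C)(C(C)C)C(C)C)c(C(=O)CO)c1O
F8 | step 5 | 4-(tert-butyldimethylsilyloxy)benzaldehyde dimethyl acetal | COC(OC)c1ccc(O[Si](C)(C)C(C)(C)C)cc1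
F9 | step 2 | 1-[2-hydroxy-4,6-bis(triisopropylsilyloxy)phenyl]ethanone | CC(=O)c1c(O)cc(O[Si](C(C)C)(C(C)C)C(C)C)cc1O[Si](C(C)C)(C(C)C)C(C)C
F10 | step 2 | 1-[2-hydroxy-3-iodo-4,6-bis(triisopropylsilyloxy)phenyl]ethanone | CC(=O)c1c(O)c(I)c(O[Si](C(C)C)(C(C)C)C(C)C)cc1O[Si](C(C)C)(C(C)C)C(C)C
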